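**Retrosynthetic overview**
- Feature: the syn C2–Cl / C3–OH pair beside the C4 ketone is read as a cis oxirane (ring of C2, C3 and O) opened by chloride at C2. Before it is a ketone, C4 carries a hydroxyl stereocenter that steers the epoxidation and is then oxidised away.
- Target ⇒ cis-2,3-epoxy-4-ketone (chloride opening) ⇒ threo cis-2,3-epoxy-4-ol (oxidation) ⇒ (4R,2Z)-allylic alcohol (hydroxyl-directed epoxidation) ⇒ ynone (transfer hydrogenation, semihydrogenation) ⇒ C4 aldehyde + propynyl Grignard (C3–C4 bond).
- C13–furan bond: Negishi coupling of a homoallylic zinc reagent with 4-bromo-2-(furan-3-ylmethyl)furan, made from 4-bromo-2-furaldehyde and 3-furyllithium, then deoxygenation of the carbinol.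
- C9–C10 bond and E-C10=C11: alkylation of 5-lithio-2,3-dihydrofuran with the iodide from (R)-citronellol (source of C6), then nickel-catalysed opening of the enol ether with MeMgBr.
- Ring order: both furans come from bought material; the oxirane is the only ring made (step 16) and it is opened again in step 18.

Key step: step 16

Remark: atoms are numbered as in the target chain, C1 (methyl on the chlorinated carbon) to C13 (CH2 on the furan). The sense of the transfer hydrogenation in step 14 is assigned on the assumption that the alkyne takes the place that the aryl group has in aryl ketones.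

**Route**

Step 1
Reactants: 1 (R)-citronellol
Product: 2 tert-butyl{[(3R)-3,7-dimethyloct-6-en-1-yl]oxy}dimethylsilane
Conditions: TBSCl, imidazole, DMF, 0 °C → rt
Reagents that add atoms: tert-butyldimethylsilyl chloride, CC(C)(C)[Si](C)(C)Cl
Why: Imidazole-promoted silylation of the primary alcohol (TBS protection) masks the future C4 oxygen for the organometallic steps and does not touch the C6 stereocenter.

Step 2
Reactants: 2 tert-butyl{[(3R)-3,7-dimethyloct-6-en-1-yl]oxy}dimethylsilane
Product: 4 (4R)-6-[(tert-butyldimethylsilyl)oxy]-4-methylhexan-1-ol, via secondary ozonide 3 (not isolated)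
Conditions: O3, CH2Cl2, –78 °C; then NaBH4, MeOH, –78 °C → rt
Reagents that add atoms: ozone, [O-][O+]=O
Why: Reductive ozonolysis cleaves the only alkene and NaBH4 reduces the ozonide directly, so the future C9 appears as a primary alcohol while the silyl ether stays intact.

Step 3
Reactants: 4 (4R)-6-[(tert-butyldimethylsilyl)oxy]-4-methylhexan-1-ol
Product: 5 tert-butyl{[(3R)-6-iodo-3-methylhexyl]oxy}dimethylsilane
Conditions: I2, PPh3, imidazole, CH2Cl2, 0 °C → rt
Reagents that add atoms: iodine, II
Why: Garegg–Samuelsson (Appel-type) iodination displaces the oxyphosphonium ion of the primary alcohol by iodide in an SN2 step under neutral conditions that the TBS ether tolerates.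

Step 4
Reactants: 5 tert-butyl{[(3R)-6-iodo-3-methylhexyl]oxy}dimethylsilane; 6 2,3-dihydrofuran
Product: 8 tert-butyl{[(3R)-6-(4,5-dihydrofuran-2-yl)-3-methylhexyl]oxy}dimethylsilane, via 5-lithio-2,3-dihydrofuran 7 (not isolated)
Conditions: 6, t-BuLi, THF, –78 → 0 °C; then 5, THF, –30 °C → rt; basic work-up
Reagents that add atoms: none
Why: t-BuLi removes the vinylic hydrogen next to oxygen and the α-alkoxyvinyllithium is alkylated by the primary iodide (SN2), which forms the C9–C10 bond; the acid-labile enol ether is carried on without silica chromatography.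

Step 5
Reactants: 8 tert-butyl{[(3R)-6-(4,5-dihydrofuran-2-yl)-3-methylhexyl]oxy}dimethylsilane
Product: 9 (3E,7R)-9-[(tert-butyldimethylsilyl)oxy]-4,7-dimethylnon-3-en-1-ol
Conditions: MeMgBr, NiCl2(PPh3)2 (5 mol%), toluene, 80 °C
Reagents that add atoms: methylmagnesium bromide, C[Mg]Br
Why: Nickel-catalysed Kumada-type coupling at the enol ether C–O bond replaces the ring oxygen on C10 by methyl with retention of alkene geometry, so the cis relation of O and C12 in the ring becomes the E-trisubstituted C10=C11 alkene and the released oxygen is the C13 alcohol.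

Step 6
Reactants: 9 (3E,7R)-9-[(tert-butyldimethylsilyl)oxy]-4,7-dimethylnon-3-en-1-ol
Product: 10 tert-butyl{[(3R,6E)-9-iodo-3,7-dimethylnon-6-en-1-yl]oxy}dimethylsilane
Conditions: I2, PPh3, imidazole, CH2Cl2, 0 °C
Reagents that add atoms: iodine, II
Why: Garegg–Samuelsson iodination of the primary homoallylic alcohol proceeds by SN2 displacement without touching the trisubstituted alkene or the silyl ether.

Step 7
Reactants: 11 3-bromofuran; 12 4-bromo-2-furaldehyde
Product: 14 (4-bromofuran-2-yl)(furan-3-yl)methanol (racemic), via 3-furyllithium 13 (not isolated)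
Conditions: 11, n-BuLi, THF, –78 °C; then 12, –78 °C; aq. NH4Cl
Reagents that add atoms: none
Why: Bromine–lithium exchange at –78 °C (kept cold so the 3-lithio species does not isomerise) and 1,2-addition to the aldehyde, which is faster than exchange at the ring bromide of 12, give the bis-furyl carbinol, whose racemic centre is removed in the next step.

Step 8
Reactants: 14 (4-bromofuran-2-yl)(furan-3-yl)methanol
Product: 15 4-bromo-2-(furan-3-ylmethyl)furan
Conditions: Et3SiH (3 equiv), TFA, CH2Cl2, –20 → 0 °C
Reagents that add atoms: none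
Why: Ionic hydrogenation: TFA ionises the carbinol to a furfuryl cation stabilised by both rings and Et3SiH traps it by hydride transfer, with low temperature and excess silane limiting acid-induced furan oligomerisation.

Step 9
Reactants: 10 tert-butyl{[(3R,6E)-9-iodo-3,7-dimethylnon-6-en-1-yl]oxy}dimethylsilane; 15 4-bromo-2-(furan-3-ylmethyl)furan
Product: 17 tert-butyl{[(3R,6E)-9-[5-(furan-3-ylmethyl)furan-3-yl]-3,7-dimethylnon-6-en-1-yl]oxy}dimethylsilane, via homoallylic zinc iodide 16 (not isolated)
Conditions: 10, Zn dust (activated with BrCH2CH2Br, TMSCl), LiCl, THF, 40 °C; then 15, Pd(OAc)2 (2 mol%), SPhos (4 mol%), THF, 50 °C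
Reagents that add atoms: none
Why: LiCl-assisted zinc insertion into the primary C–I bond followed by Negishi sp3–sp2 coupling (oxidative addition of zerovalent palladium to the furyl C–Br bond, transmetalation, reductive elimination) forms the C13–furan bond, and the bulky biaryl phosphine suppresses β-hydride elimination.

Step 10
Reactants: 17 tert-butyl{[(3R,6E)-9-[5-(furan-3-ylmethyl)furan-3-yl]-3,7-dimethylnon-6-en-1-yl]oxy}dimethylsilane
Product: 18 (3R,6E)-9-[5-(furan-3-ylmethyl)furan-3-yl]-3,7-dimethylnon-6-en-1-ol
Conditions: TBAF, THF, 0 °C → rt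
Reagents that add atoms: none
Why: Fluoride cleaves the Si–O bond (desilylation) and frees the C4 primary alcohol without affecting the alkene or the furans.

Step 11
Reactants: 18 (3R,6E)-9-[5-(furan-3-ylmethyl)furan-3-yl]-3,7-dimethylnon-6-en-1-ol
Product: 19 (3R,6E)-9-[5-(furan-3-ylmethyl)furan-3-yl]-3,7-dimethylnon-6-enal
Conditions: DMP, NaHCO3, CH2Cl2, 0 °C → rt
Reagents that add atoms: none
Why: Dess–Martin oxidation gives the C4 aldehyde under buffered conditions that spare the furans and cannot epimerise C6, which is β to the carbonyl.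

Step 12
Reactants: 19 (3R,6E)-9-[5-(furan-3-ylmethyl)furan-3-yl]-3,7-dimethylnon-6-enal; 20 1-propynylmagnesium bromide
Product: 21 (6R,10E)-13-[5-(furan-3-ylmethyl)furan-3-yl]-6,10-dimethyltridec-10-en-2-yn-4-ol (both C4 epimers)
Conditions: THF, –20 → 0 °C; aq. NH4Cl
Reagents that add atoms: none
Why: Grignard 1,2-addition of the alkynyl nucleophile to the aldehyde forms the C3–C4 bond; the C4 configuration is not controlled here and does not matter because the carbinol is oxidised next.

Step 13
Reactants: 21 (6R,10E)-13-[5-(furan-3-ylmethyl)furan-3-yl]-6,10-dimethyltridec-10-en-2-yn-4-ol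
Product: 22 (6R,10E)-13-[5-(furan-3-ylmethyl)furan-3-yl]-6,10-dimethyltridec-10-en-2-yn-4-one
Conditions: DMP, NaHCO3, CH2Cl2, 0 °C
Reagents that add atoms: none
Why: Dess–Martin oxidation of the propargylic alcohol gives the conjugated ynone, the substrate class best suited to catalytic asymmetric reduction.

Step 14
Reactants: 22 (6R,10E)-13-[5-(furan-3-ylmethyl)furan-3-yl]-6,10-dimethyltridec-10-en-2-yn-4-one
Product: 23 (4R,6R,10E)-13-[5-(furan-3-ylmethyl)furan-3-yl]-6,10-dimethyltridec-10-en-2-yn-4-ol
Conditions: Ru[(R,R)-TsDPEN](p-cymene) (2 mol%; from RuCl[(R,R)-TsDPEN](p-cymene) and KOH), i-PrOH, rt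
Reagents that add atoms: none
Why: Noyori asymmetric transfer hydrogenation: the divalent ruthenium hydride/amine complex passes hydride and proton to the C=O through a six-membered transition state, so the (R,R) ligand should set the (4R) carbinol under catalyst control while the alkyne, the alkene and the furans are not reduced.

Step 15
Reactants: 23 (4R,6R,10E)-13-[5-(furan-3-ylmethyl)furan-3-yl]-6,10-dimethyltridec-10-en-2-yn-4-ol
Product: 24 (2Z,4R,6R,10E)-13-[5-(furan-3-ylmethyl)furan-3-yl]-6,10-dimethyltrideca-2,10-dien-4-ol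
Conditions: H2 (1 atm), Pd/CaCO3 poisoned with Pb(OAc)2, quinoline, EtOAc, rt
Reagents that add atoms: none
Why: Lindlar semihydrogenation adds hydrogen syn on the poisoned palladium surface to give the Z alkene, and quinoline stops the reaction before over-reduction or attack on the trisubstituted alkene and the furans.

Step 16
Reactants: 24 (2Z,4R,6R,10E)-13-[5-(furan-3-ylmethyl)furan-3-yl]-6,10-dimethyltrideca-2,10-dien-4-ol
Product: 25 (2R,3S,4R,6R,10E)-2,3-epoxy-13-[5-(furan-3-ylmethyl)furan-3-yl]-6,10-dimethyltridec-10-en-4-ol (cis-oxirane, threo to the C4 hydroxyl)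
Conditions: Ti(O-i-Pr)4 (0.3 equiv), t-BuOOH (anhydrous, in decane, 1.5 equiv), 4 Å MS, CH2Cl2, –20 °C
Reagents that add atoms: tert-butyl hydroperoxide, CC(C)(C)OO
Why: The C4 hydroxyl of 24 exchanges for isopropoxide on tetravalent titanium, which also binds tert-butyl peroxide through both oxygens, and the activated peroxide oxygen is passed to C2=C3 inside this complex in one concerted step (closest known reaction type: hydroxyl-directed Ti(O-i-Pr)4/t-BuOOH epoxidation of secondary allylic alcohols, the tartrate-free counterpart of the Sharpless epoxidation). The oxirane closes by [2+1] oxygen-atom transfer in which both C–O bonds form on the same alkene face, so the Z geometry becomes a cis ring. C2 and C3 are set together by the (4R) carbinol: allylic 1,3-strain between the C1 methyl and the C4 substituents keeps C4–H in the alkene plane, which fixes the hydroxyl on one face, and oxygen arrives on that face to give the threo (2R,3S,4R) isomer. The step needs facial selectivity relative to C4, secured by that strain, which is specific to the Z alkene, and chemoselectivity over C10=C11 and both furans, secured because only an alkene within reach of the titanium alkoxide is oxidised and 24 has a single hydroxyl. Any erythro isomer is a diastereomer and should be removed by chromatography here, before C4 is oxidised.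

Step 17
Reactants: 25 (2R,3S,4R,6R,10E)-2,3-epoxy-13-[5-(furan-3-ylmethyl)furan-3-yl]-6,10-dimethyltridec-10-en-4-ol
Product: 26 (2R,3R,6R,10E)-2,3-epoxy-13-[5-(furan-3-ylmethyl)furan-3-yl]-6,10-dimethyltridec-10-en-4-one (cis-epoxy ketone)
Conditions: DMP, NaHCO3, CH2Cl2, 0 °C → rt
Reagents that add atoms: none
Why: Dess–Martin oxidation under bicarbonate buffer turns the C4 carbinol into the ketone without opening the oxirane or epimerising C3, and so removes the relay stereocenter once it has done its work.

Step 18
Reactants: 26 (2R,3R,6R,10E)-2,3-epoxy-13-[5-(furan-3-ylmethyl)furan-3-yl]-6,10-dimethyltridec-10-en-4-one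
Product: 27 (2S,3S,6R,10E)-2-chloro-13-[5-(furan-3-ylmethyl)furan-3-yl]-3-hydroxy-6,10-dimethyltridec-10-en-4-one (target)
Conditions: MgCl2 (anhydrous, 3 equiv), MeCN, 0 °C → rt; aq. NH4Cl
Reagents that add atoms: magnesium chloride, Cl[Mg]Cl
Why: Magnesium chelated between the ketone and oxirane oxygens activates the ring and chloride attacks C2 from the rear (anti opening of an α,β-epoxy carbonyl compound by a magnesium halide to the β-halo-α-hydroxy product), because developing positive charge is tolerated at C2 but not at C3 next to the carbonyl; inversion at C2 and retention at C3 give the (2S,3S) syn chlorohydrin.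

**Compound list**
1 | (R)-citronellol, (3R)-3,7-dimethyloct-6-en-1-ol | C[C@H](CCC=C(C)C)CCO | starting material
2 | tert-butyl{[(3R)-3,7-dimethyloct-6-en-1-yl]oxy}dimethylsilane | CC(C)=CCC[C@@H](C)CCO[Si](C)(C)C(C)(C)C | intermediate
3 | secondary ozonide of 2, 3-[(3R)-5-(tert-butyldimethylsilyloxy)-3-methylpentyl]-5,5-dimethyl-1,2,4-trioxolane | CC1(C)OOC(CC[C@@H](C)CCO[Si](C)(C)C(C)(C)C)O1 | intermediate (not isolated)
4 | (4R)-6-[(tert-butyldimethylsilyl)oxy]-4-methylhexan-1-ol | OCCC[C@@H](C)CCO[Si](C)(C)C(C)(C)C | intermediate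
5 | tert-butyl{[(3R)-6-iodo-3-methylhexyl]oxy}dimethylsilane | ICCC[C@@H](C)CCO[Si](C)(C)C(C)(C)C | intermediate
6 | 2,3-dihydrofuran | C1CC=CO1 | starting material
7 | 5-lithio-2,3-dihydrofuran | [Li]C1=CCCO1 | intermediate (not isolated)
8 | tert-butyl{[(3R)-6-(4,5-dihydrofuran-2-yl)-3-methylhexyl]oxy}dimethylsilane | C1=C(CCC[C@@H](C)CCO[Si](C)(C)C(C)(C)C)OCC1 | intermediate
9 | (3E,7R)-9-[(tert-butyldimethylsilyl)oxy]-4,7-dimethylnon-3-en-1-ol | C/C(=C\CCO)CCC[C@@H](C)CCO[Si](C)(C)C(C)(C)C | intermediate
10 | tert-butyl{[(3R,6E)-9-iodo-3,7-dimethylnon-6-en-1-yl]oxy}dimethylsilane | C/C(=C\CCI)CCC[C@@H](C)CCO[Si](C)(C)C(C)(C)C | intermediate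
11 | 3-bromofuran | Brc1ccoc1 | starting material
12 | 4-bromo-2-furaldehyde | O=Cc1cc(Br)co1 | starting material
13 | 3-furyllithium | [Li]c1ccoc1 | intermediate (not isolated)
14 | (4-bromofuran-2-yl)(furan-3-yl)methanol, racemic | OC(c1cc(Br)co1)c1ccoc1 | intermediate
15 | 4-bromo-2-(furan-3-ylmethyl)furan | Brc1coc(Cc2ccoc2)c1 | intermediate
16 | [(3E,7R)-9-(tert-butyldimethylsilyloxy)-4,7-dimethylnon-3-en-1-yl]zinc iodide | C/C(=C\CC[Zn]I)CCC[C@@H](C)CCO[Si](C)(C)C(C)(C)C | intermediate (not isolated)
17 | tert-butyl{[(3R,6E)-9-[5-(furan-3-ylmethyl)furan-3-yl]-3,7-dimethylnon-6-en-1-yl]oxy}dimethylsilane | C/C(=C\CCc1coc(Cc2ccoc2)c1)CCC[C@@H](C)CCO[Si](C)(C)C(C)(C)C | intermediate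
18 | (3R,6E)-9-[5-(furan-3-ylmethyl)furan-3-yl]-3,7-dimethylnon-6-en-1-ol | C/C(=C\CCc1coc(Cc2ccoc2)c1)CCC[C@@H](C)CCO | intermediate
19 | (3R,6E)-9-[5-(furan-3-ylmethyl)furan-3-yl]-3,7-dimethylnon-6-enal | C/C(=C\CCc1coc(Cc2ccoc2)c1)CCC[C@@H](C)CC=O | intermediate
20 | 1-propynylmagnesium bromide | CC#C[Mg]Br | starting material
21 | (6R,10E)-13-[5-(furan-3-ylmethyl)furan-3-yl]-6,10-dimethyltridec-10-en-2-yn-4-ol, both C4 epimers | C/C(=C\CCc1coc(Cc2ccoc2)c1)CCC[C@@H](C)CC(O)C#CC | intermediate
22 | (6R,10E)-13-[5-(furan-3-ylmethyl)furan-3-yl]-6,10-dimethyltridec-10-en-2-yn-4-one | C/C(=C\CCc1coc(Cc2ccoc2)c1)CCC[C@@H](C)CC(=O)C#CC | intermediate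
23 | (4R,6R,10E)-13-[5-(furan-3-ylmethyl)furan-3-yl]-6,10-dimethyltridec-10-en-2-yn-4-ol | C/C(=C\CCc1coc(Cc2ccoc2)c1)CCC[C@@H](C)C[C@@H](O)C#CC | intermediate
24 | (2Z,4R,6R,10E)-13-[5-(furan-3-ylmethyl)furan-3-yl]-6,10-dimethyltrideca-2,10-dien-4-ol | C/C(=C\CCc1coc(Cc2ccoc2)c1)CCC[C@@H](C)C[C@@H](O)/C=C\C | intermediate
25 | (2R,3S,4R,6R,10E)-2,3-epoxy-13-[5-(furan-3-ylmethyl)furan-3-yl]-6,10-dimethyltridec-10-en-4-ol | C/C(=C\CCc1coc(Cc2ccoc2)c1)CCC[C@@H](C)C[C@@H](O)[C@@H]1O[C@@H]1C | intermediate
26 | (2R,3R,6R,10E)-2,3-epoxy-13-[5-(furan-3-ylmethyl)furan-3-yl]-6,10-dimethyltridec-10-en-4-one | C/C(=C\CCc1coc(Cc2ccoc2)c1)CCC[C@@H](C)CC(=O)[C@@H]1O[C@@H]1C | intermediate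
27 | (2S,3S,6R,10E)-2-chloro-13-[5-(furan-3-ylmethyl)furan-3-yl]-3-hydroxy-6,10-dimethyltridec-10-en-4-one | C/C(=C\CCc1coc(Cc2ccoc2)c1)CCC[C@@H](C)CC(=O)[C@H](O)[C@H](C)Cl | target

**Step count**
Total: 18 steps. Longest linear sequence: 16 steps (steps 1–6 and 9–18); steps 7–8 make the bisfuran bromide that enters at step 9.

**Steps most likely to fail**

Step 18 (chloride opening). Chloride may attack C3, which the carbonyl activates toward direct displacement, instead of C2. The opening may also stall because MgCl2 is a weak chloride donor, or the product may lose HCl or epimerise at C3 on long exposure to the Lewis acid. The fallback reverses the order of opening and oxidation so that the free C4 hydroxyl, not the ketone, controls the regiochemistry. It sets out from 25, which is treated with TiCl(O-i-Pr)3 in CH2Cl2 at 0 °C. Chloride is then delivered from the titanium alkoxide of the C4 hydroxyl to the distal oxirane carbon C2 with inversion, the established distal opening of 2,3-epoxy alcohols, to give the chlorodiol (2S,3S,4R,6R,10E)-2-chloro-13-[5-(furan-3-ylmethyl)furan-3-yl]-6,10-dimethyltridec-10-ene-3,4-diol F1. Its C4 carbinol is less hindered than the C3 carbinol and is not deactivated by a vicinal chlorine, so it should be oxidised selectively with catalytic TEMPO and PhI(OAc)2 in CH2Cl2. The fallback comes back to the route at 27.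

Step 16 (key epoxidation). Facial discrimination may be incomplete, so that the erythro isomer forms. Oxygen transfer to the hindered Z alkene may also be slow enough for isopropoxide to open the product on titanium, or for the furans to be oxidised on long exposure. The fallback moves the facial choice from the substrate conformation to a chiral catalyst. It sets out from 24, which is epoxidised with VO(O-i-Pr)3, a C2-symmetric chiral bis-hydroxamic acid ligand and t-BuOOH in toluene at 0 °C. The ligand enantiomer is chosen so that catalyst and allylic strain favour the same face (matched double stereodifferentiation), a system that handles Z-allylic alcohols well and still oxidises only the alkene bound through its hydroxyl. It comes back to the route at 25 and passes through no new compound (F0).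

Step 8 (deoxygenation of the bis-furyl carbinol). Acid-induced oligomerisation or ring opening of the furans may compete with hydride capture of the furfuryl cation. The fallback avoids cationic intermediates. It sets out from 14, which is oxidised with MnO2 in CH2Cl2 to the ketone (4-bromofuran-2-yl)(furan-3-yl)methanone F2. Wolff–Kishner reduction under Huang-Minlon conditions (N2H4·H2O, KOH, diethylene glycol, heating) then proceeds through the hydrazone [(4-bromofuran-2-yl)(furan-3-yl)methylidene]hydrazine F3 to the methylene compound. It comes back to the route at 15.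

**Further compounds**
F1 | step 18 | (2S,3S,4R,6R,10E)-2-chloro-13-[5-(furan-3-ylmethyl)furan-3-yl]-6,10-dimethyltridec-10-ene-3,4-diol | C/C(=C\CCc1coc(Cc2ccoc2)c1)CCC[C@@H](C)C[C@@H](O)[C@H](O)[C@H](C)Cl
F0 | step 16 | none | none
F2 | step 8 | (4-bromofuran-2-yl)(furan-3-yl)methanone | O=C(c1cc(Br)co1)c1ccoc1
F3 | step 8 | [(4-bromofuran-2-yl)(furan-3-yl)methylidene]hydrazine | NN=C(c1cc(Br)co1)c1ccoc1
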